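**Plan**
1. Retrosynthetic cuts, in order: C12=C13 (ring-closing metathesis of the 11-membered ring); C31–C34 (tetronate carbanion plus aldehyde); ring C bonds C15–C27 and C21–C26 (Diels–Alder) together with the tetronate bonds O28–C29 and C31=C32; C9–C10 (Ireland–Claisen); C8–C9 (aldol condensation closing ring B); C36–C34 (enolate alkylation); C6–C7 and C5–C36 (three-component step).
2. Forward: ring A is bought with C2 in place. One operation adds the vinyl unit (C7, C8) and nitropropene (C36, C37, C9). Ring B then closes between C8 and C9, and the C10–C12 arm is delivered from a C7 ester. Rings C and D are made on a separate branch, the halves are joined at C31–C34, and the macrocycle closes last.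
3. Enabling feature: in ring A the C1 methyl is axial on C2 and trans to C7 on C6, and the fusion carbons C6 and C5 carry trans substituents (C7, and C36 with its methyl C37). This is the pattern left by anti conjugate addition of a vinyl group to (R)-5-methylcyclohexenone followed by anti capture of the enolate by nitropropene.
4. Stereochemistry: C2 from (R)-pulegone; C6 and C5 from the key step; C36 by 1,2-induction from C5; C9 and C10 by suprafacial transfer from the C7–O bond; C23 from (R)-propylene oxide; C15, C21 and C27 from an exo Diels–Alder reaction with a dienophile made from (R)-lactic acid; the (E)-C12=C13 alkene from the ring closure.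

Key step: step 6

Remark: atoms are labelled 1–38 in the order of the target SMILES, oxygens counted (ring A = C2–C6 and C38; ring B = C5–C9 and C36; ring C = C15, C17, C18, C21, C26, C27; tetronate ring D = C27–C32; ketone carbon C34). The side-chain methine formed in the key step (future C36) is assumed to arise as an epimer mixture and is set only in step 9.

**Route**

Step 1
Reactants: 1 (R)-pulegone
Product: 2 pulegone oxide
Conditions: 30% H2O2, LiOH·H2O, MeOH, 0 °C to rt
Reagents that add atoms: hydrogen peroxide, OO
Why: Nucleophilic (Weitz–Scheffer) epoxidation of the enone with alkaline peroxide should give the epoxy ketone, and the new spiro centre may form as a mixture because it is destroyed in step 2.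

Step 2
Reactants: 2 pulegone oxide
Product: 4 (5R)-5-methyl-2-(phenylsulfanyl)cyclohexan-1-one, via ring-opened sodium alkoxide 3 (not isolated)
Conditions: PhSNa, THF, 65 °C; H2O
Reagents that add atoms: sodium benzenethiolate, [Na+].[S-]c1ccccc1
Why: Thiolate opening of the α,β-epoxy ketone at the α-carbon gives a β-alkoxide that should fragment by retro-aldol loss of acetone, which leaves the methyl-bearing centre (future C2) untouched and gives a cis/trans sulfide mixture that converges in step 3.

Step 3
Reactants: 4 (5R)-5-methyl-2-(phenylsulfanyl)cyclohexan-1-one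
Product: 6 (R)-5-methylcyclohex-2-en-1-one, via sulfoxide 5 (not isolated)
Conditions: mCPBA, CH2Cl2, −78 °C; then CaCO3, toluene, 110 °C
Reagents that add atoms: none
Why: Sulfide oxidation followed by thermal syn-elimination of the sulfoxide, whose only β-hydrogens lie on the CH2 away from the carbonyl, should give the conjugated enone without touching the remote stereocentre.

Step 4
Reactants: 7 nitromethane; 8 acetaldehyde
Product: 9 1-nitropropan-2-ol
Conditions: NaOH (cat.), H2O/EtOH, 0 °C to rt
Reagents that add atoms: none
Why: Base-catalysed Henry (nitroaldol) addition should give the β-nitro alcohol, whose racemic carbinol centre is removed in step 5.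

Step 5
Reactants: 9 1-nitropropan-2-ol
Product: 11 (E)-1-nitroprop-1-ene, via mesylate 10 (not isolated)
Conditions: MsCl, Et3N, CH2Cl2, 0 °C
Reagents that add atoms: none
Why: Mesylation and E1cB elimination is the usual dehydration of a β-nitro alcohol and should give the more stable (E)-nitroalkene.

Step 6
Reactants: 6 (R)-5-methylcyclohex-2-en-1-one; 12 vinylmagnesium bromide; 11 (E)-1-nitroprop-1-ene
Product: 15 (2R,3S,5R)-3-ethenyl-5-methyl-2-(1-nitropropan-2-yl)cyclohexan-1-one, via bromomagnesium enolate 13 (not isolated), via bromomagnesium nitronate 14 (not isolated)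
Conditions: CuBr·SMe2 (20 mol %), THF, −78 °C; then 11, −78 to −40 °C; AcOH, −78 °C
Reagents that add atoms: none
Why: CuBr·SMe2 converts the Grignard reagent into a vinylcuprate that adds 1,4 to 6 by axial attack on the half-chair that keeps the methyl group pseudo-equatorial, so C7 should end trans to the C1 methyl (new centre C6) and enolate 13 is formed regiospecifically. Enolate 13 then attacks the β-carbon of the nitroalkene (Michael addition) on the face anti to the new vinyl group, which sets C5 trans to C6 and gives nitronate 14; this is inert to further addition and is protonated by the cold acid quench. The closest known reaction type is the three-component conjugate addition of a cuprate to a cyclohexenone with trapping of the enolate by a nitroalkene. No ring is closed; the two bonds C6–C7 and C5–C36 are formed. C6 and C5 are both controlled by the purchased C2 centre (1,3-trans, then 1,2-trans), whereas C36 forms without control and is erased in step 9. The step needs 1,4- over 1,2-addition (secured by copper), one non-equilibrated enolate (secured by low temperature and fast capture) and no nitroalkene polymerisation (secured by slow addition at −78 °C).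

Step 7
Reactants: 15 nitro ketone
Product: 17 2-[(1R,2S,4S)-2-ethenyl-4-methylcyclohexyl]-1-nitropropane, via tosylhydrazone 16 (not isolated)
Conditions: TsNHNH2, EtOH, 50 °C; then catecholborane, CHCl3, 0 °C; NaOAc·3H2O, 60 °C
Reagents that add atoms: none
Why: Tosylhydrazone formation, hydride reduction with catecholborane and acetate-triggered loss of sulfinate and N2 (Caglioti-type deoxygenation) should turn the C4 carbonyl into CH2 while sparing the vinyl and nitro groups, and C5 already has the stable trans arrangement.

Step 8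
Reactants: 17 nitroalkane
Product: 19 methyl 2-[(1R,2S,4S)-2-ethenyl-4-methylcyclohexyl]propanoate, via carboxylic acid 18 (not isolated)
Conditions: NaNO2, AcOH, DMSO, 35 °C; then MeI, K2CO3, DMF, rt
Reagents that add atoms: water, O; iodomethane, CI
Why: The oxidative Nef reaction of a primary nitroalkane with nitrite and acetic acid (through the nitrolic acid) should give the carboxylic acid that becomes C9, and carboxylate alkylation gives the methyl ester with C36 still an epimer mixture.

Step 9
Reactants: 19 methyl ester
Product: 21 methyl (2R)-3-(benzyloxy)-2-[(1R,2S,4S)-2-ethenyl-4-methylcyclohexyl]-2-methylpropanoate, via lithium enolate 20 (not isolated)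
Conditions: LiN(iPr)2 (LDA), THF, −78 °C; then BOMCl, −78 to −20 °C
Reagents that add atoms: benzyl chloromethyl ether, ClCOCc1ccccc1
Why: Alkylation of the fully substituted ester enolate, on which both C36 epimers converge, should set C36 by 1,2-induction because allylic 1,3-strain holds the C5–H bond in the enolate plane and the electrophile (future C34) enters from the face flanked by C4H2, away from C6 where it would meet C7 in a syn-pentane contact; the outcome does not depend on enolate geometry.

Step 10
Reactants: 21 quaternary ester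
Product: 22 (2R)-3-(benzyloxy)-2-[(1R,2S,4S)-2-ethenyl-4-methylcyclohexyl]-2-methylpropanal
Conditions: iBu2AlH, CH2Cl2, −78 °C; aq. sodium potassium tartrate
Reagents that add atoms: none
Why: Partial reduction of the hindered α-quaternary methyl ester with iBu2AlH at low temperature should stop at the aluminium hemiacetal and release the C9 aldehyde on work-up.

Step 11
Reactants: 22 aldehyde
Product: 23 (2R)-2-[(1R,2R,4S)-2-acetyl-4-methylcyclohexyl]-3-(benzyloxy)-2-methylpropanal
Conditions: PdCl2 (10 mol %), CuCl, O2 (1 atm), DMF/H2O 7:1, rt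
Reagents that add atoms: water, O
Why: Wacker oxidation of the monosubstituted alkene should give the methyl ketone with Markovnikov selectivity, so the vinyl carbons become the C7 carbonyl and the C8 methyl while the non-enolisable aldehyde is spared.

Step 12
Reactants: 23 keto aldehyde
Product: 25 ring B enone, via aldol 24 (not isolated)
Conditions: KOH, MeOH, 0 to 50 °C
Reagents that add atoms: none
Why: Intramolecular aldol condensation of the methyl ketone enolate (C8) with the non-enolisable aldehyde (C9) should close ring B as a cyclohexenone (6-enolendo-exo-trig), and C6, the only epimerisable centre, keeps the more stable trans ring fusion.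

Step 13
Reactants: 25 ring B enone
Product: 26 equatorial allylic alcohol
Conditions: NaBH4, CeCl3·7H2O, MeOH, −78 to −20 °C
Reagents that add atoms: none
Why: Luche 1,2-reduction, in which hydride should add axially to C7 on the face of the axial C5–H, gives the equatorial C7 alcohol (cis to methyl C37).

Step 14
Reactants: 26 equatorial allylic alcohol
Product: 27 axial propanoate
Conditions: EtCO2H, PPh3, DIAD, toluene, 0 °C to rt
Reagents that add atoms: propanoic acid, CCC(=O)O
Why: Mitsunobu esterification proceeds with SN2 inversion at C7 and should place the propanoate axial, cis to the CH2OBn group (C34) on C36.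

Step 15
Reactants: 27 axial propanoate
Product: 30 Claisen acid, via silyl ketene acetal 28 (not isolated), via trimethylsilyl ester 29 (not isolated)
Conditions: LiN(iPr)2, THF, −78 °C; TMSCl, Et3N, −78 °C to rt, then 55 °C; 1 M HCl
Reagents that add atoms: none
Why: In this Ireland–Claisen rearrangement kinetic enolisation in THF should give the (E)-silyl ketene acetal, the [3,3] shift turns the axial C7–O bond suprafacially into the C9–C10 bond (arm cis to C34, alkene moved to C7=C8), and C10 follows from the boat-like transition state expected for cyclohexenyl esters, since the chair would force the silyloxy group over ring B against the axial C5–H.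

Step 16
Reactants: 30 Claisen acid
Product: 31 primary alcohol (C12–OH)
Conditions: LiAlH4, THF, 0 °C to rt
Reagents that add atoms: none
Why: Hydride reduction of the carboxylic acid should give the C12 alcohol and leave the benzyl ether and the ring alkene untouched.

Step 17
Reactants: 31 primary alcohol
Product: 32 α-branched aldehyde (C12)
Conditions: Dess–Martin periodinane, NaHCO3, CH2Cl2, 0 °C to rt
Reagents that add atoms: none
Why: Buffered Dess–Martin oxidation should give the aldehyde under non-epimerising conditions, so C10 is retained.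

Step 18
Reactants: 32 α-branched aldehyde
Product: 33 terminal alkene (C12=CH2)
Conditions: Ph3PCH3Br, KN(SiMe3)2, THF, 0 °C; then 32, −78 to 0 °C
Reagents that add atoms: methyltriphenylphosphonium bromide, [Br-].C[P+](c1ccccc1)(c1ccccc1)c1ccccc1
Why: Wittig methylenation with the non-stabilised ylide at low temperature should convert the aldehyde into the terminal alkene faster than it can enolise, so C10 is not epimerised.

Step 19
Reactants: 33 terminal alkene
Product: 34 neopentyl alcohol (C34–OH)
Conditions: lithium 4,4′-di-tert-butylbiphenylide (LiDBB), THF, −78 °C; MeOH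
Reagents that add atoms: none
Why: Single-electron reductive cleavage of the benzyl ether (dissolving-metal type debenzylation) should free the C34 alcohol without reducing the isolated alkenes, which hydrogenolysis would attack.

Step 20
Reactants: 34 neopentyl alcohol
Product: 35 decalin aldehyde
Conditions: Dess–Martin periodinane, NaHCO3, CH2Cl2, rt
Reagents that add atoms: none
Why: Dess–Martin oxidation of the neopentyl alcohol should give the C34 aldehyde, which has no α-hydrogen and so cannot epimerise or enolise.

Step 21
Reactants: 36 prop-2-yn-1-ol; 37 (R)-2-methyloxirane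
Product: 39 (5R)-hex-2-yne-1,5-diol, via dilithium salt 38 (not isolated)
Conditions: LiNH2 (2.2 equiv), NH3 (l)/THF, −33 °C; then 37; NH4Cl
Reagents that add atoms: none
Why: The acetylide carbon of the propargyl alcohol dianion should open the epoxide by SN2 attack at its CH2 terminus, so the (R) carbinol centre (C23) is carried over unchanged.

Step 22
Reactants: 39 (5R)-hex-2-yne-1,5-diol
Product: 40 (2E,5R)-2-(tributylstannyl)hex-2-ene-1,5-diol
Conditions: Bu3SnH, Mo(CO)3(CNtBu)3 (5 mol %), hydroquinone, THF, 55 °C
Reagents that add atoms: tributyltin hydride, CCCC[SnH](CCCC)CCCC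
Why: Molybdenum-catalysed syn-hydrostannation of the propargylic alcohol should place tin on the alkyne carbon next to CH2OH, which fixes the C18=C21 geometry (C19 and C22 cis).

Step 23
Reactants: 41 pent-1-en-4-yne
Product: 43 (1E)-1-iodo-2-methylpenta-1,4-diene, via alkenylalane 42 (not isolated)
Conditions: Me3Al, Cp2ZrCl2 (25 mol %), CH2Cl2, 0 °C to rt; then I2, THF, −30 °C
Reagents that add atoms: trimethylaluminium, C[Al](C)C; iodine, II
Why: Zirconium-catalysed carboalumination should add methyl and aluminium syn across the terminal alkyne only, and iodinolysis with retention gives the (E)-vinyl iodide that becomes C15=C17.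

Step 24
Reactants: 40 vinylstannane; 43 vinyl iodide
Product: 44 (2Z,5R)-2-[(1E)-2-methylpenta-1,4-dien-1-yl]hex-2-ene-1,5-diol
Conditions: Pd(PPh3)4 (5 mol %), CuI, CsF, DMF, 45 °C
Reagents that add atoms: none
Why: Stille coupling of the hindered 1,1-disubstituted vinylstannane, assisted by copper iodide and fluoride, should join C17 to C18 with retention of both alkene geometries.

Step 25
Reactants: 44 diene diol
Product: 45 bis-silyl diene
Conditions: TBSCl, imidazole, DMF, rt
Reagents that add atoms: tert-butyldimethylsilyl chloride, CC(C)(C)[Si](C)(C)Cl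
Why: Standard silylation of the primary and the secondary alcohol should protect both hydroxyl groups until the last step.

Step 26
Reactants: 46 (R)-lactic acid; 47 pivalaldehyde
Product: 48 (2R,5R)-2-tert-butyl-5-methyl-1,3-dioxolan-4-one
Conditions: TsOH·H2O (cat.), H2SO4 (cat.), pentane, reflux, Dean–Stark
Reagents that add atoms: none
Why: Acid-catalysed acetalisation under equilibrating conditions should give the cis-dioxolanone, whose acetal centre is set by the lactic acid centre because tert-butyl and methyl prefer the same face of the ring.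

Step 27
Reactants: 48 dioxolanone
Product: 50 (R)-2-tert-butyl-5-methylidene-1,3-dioxolan-4-one, via bromide 49 (not isolated)
Conditions: NBS, AIBN (cat.), cyclohexane, 80 °C; then Et3N, Et2O, 0 °C
Reagents that add atoms: none
Why: Radical bromination at the captodative C5 position and E2 dehydrobromination should give the exocyclic alkene while the tert-butyl acetal centre, now the only stereocentre, is unaffected.

Step 28
Reactants: 45 bis-silyl diene; 50 dienophile
Product: 51 Diels–Alder adduct
Conditions: toluene, BHT, 120 °C, sealed tube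
Reagents that add atoms: none
Why: The thermal Diels–Alder reaction should close ring C (C21–C26 and C15–C27, following the larger HOMO coefficient at C21) through the transition state with the lactone carbonyl exo and the diene on the dienophile face opposite the tert-butyl group, which sets C15, C21 and C27 relative to one another (suprafacial addition to a diene of defined geometry) and in the absolute sense (acetal control).

Step 29
Reactants: 51 Diels–Alder adduct
Product: 52 tertiary α-hydroxy methyl ester
Conditions: K2CO3, MeOH, 0 °C to rt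
Reagents that add atoms: methanol, CO
Why: Methanolysis of the dioxolanone (transesterification, then collapse of the hemiacetal with loss of pivalaldehyde) should unveil the α-hydroxy methyl ester without touching C27.

Step 30
Reactants: 52 tertiary α-hydroxy methyl ester
Product: 54 spirotetronate methyl ether, via ester ylide 53 (not isolated)
Conditions: Ph3P=C=C=O, toluene, 110 °C
Reagents that add atoms: (triphenylphosphoranylidene)ketene, O=C=C=P(c1ccccc1)(c1ccccc1)c1ccccc1
Why: Addition of the tertiary alcohol to the ketene ylide and intramolecular Wittig olefination of the neighbouring ester carbonyl (domino addition–Wittig tetronate synthesis) should build ring D as its methyl enol ether without a separate acylation of the hindered alcohol.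

Step 31
Reactants: 54 spirotetronate methyl ether; 35 decalin aldehyde
Product: 56 coupled carbinol, via lithiated tetronate 55 (not isolated)
Conditions: LiN(iPr)2, THF, −78 °C; then 35, −78 to −40 °C; AcOH
Reagents that add atoms: none
Why: Deprotonation of the 4-methoxybutenolide at its α-carbon (C31) and 1,2-addition of the vinyllithium to the non-enolisable aldehyde should form the C31–C34 bond, the carbinol centre arising as a mixture that is removed in step 32.

Step 32
Reactants: 56 coupled carbinol
Product: 57 seco ketone
Conditions: Dess–Martin periodinane, NaHCO3, CH2Cl2, rt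
Reagents that add atoms: none
Why: Dess–Martin oxidation of the secondary alcohol should give the C34 ketone of the 3-acyl tetronate.

Step 33
Reactants: 57 seco ketone
Product: 58 protected macrocycle
Conditions: second-generation Grubbs catalyst RuCl2(=CHPh)(PCy3)(H2IMes) (10 mol %), CH2Cl2 (1 mM), 40 °C
Reagents that add atoms: none
Why: Ring-closing metathesis of the two monosubstituted alkenes should close the 11-membered ring with loss of ethylene, the hindered ring alkenes being inert, and the bridged ring is expected to favour the (E)-C12=C13 alkene under the reversible conditions.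

Step 34
Reactants: 58 protected macrocycle
Product: 59 bis-silyl tetronic acid
Conditions: LiCl, DMSO, 50 °C; aq. citric acid
Reagents that add atoms: none
Why: SN2 demethylation of the vinylogous methyl ester by chloride, a standard release of 3-acyl tetronic acids, should leave the silyl ethers in place.

Step 35
Reactants: 59 bis-silyl tetronic acid
Product: 60 target CNP0189906.1
Conditions: HF·pyridine, pyridine/THF, 0 °C to rt
Reagents that add atoms: none
Why: Fluoride-mediated cleavage of both silyl ethers should give the target, whose acyl tetronic acid and alkenes tolerate buffered HF.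

**Compound list**

1 | (R)-pulegone, (5R)-5-methyl-2-(propan-2-ylidene)cyclohexan-1-one | C[C@@H]1CCC(=C(C)C)C(=O)C1 | starting material
2 | pulegone oxide, (6R)-2,2,6-trimethyl-1-oxaspiro[2.5]octan-4-one (both epoxide diastereomers) | C[C@@H]1CCC2(OC2(C)C)C(=O)C1 | intermediate
3 | sodium 2-[(4R)-4-methyl-2-oxo-1-(phenylsulfanyl)cyclohexyl]propan-2-olate (not isolated) | C[C@@H]1CCC(Sc2ccccc2)(C(C)(C)O[Na])C(=O)C1 | intermediate
4 | (5R)-5-methyl-2-(phenylsulfanyl)cyclohexan-1-one (cis/trans mixture) | C[C@@H]1CCC(Sc2ccccc2)C(=O)C1 | intermediate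
5 | (5R)-5-methyl-2-(phenylsulfinyl)cyclohexan-1-one (not isolated) | C[C@@H]1CCC(S(=O)c2ccccc2)C(=O)C1 | intermediate
6 | (R)-5-methylcyclohex-2-en-1-one | C[C@@H]1CC=CC(=O)C1 | intermediate
7 | nitromethane | C[N+](=O)[O-] | starting material
8 | acetaldehyde | CC=O | starting material
9 | 1-nitropropan-2-ol (racemic) | CC(O)C[N+](=O)[O-] | intermediate
10 | 1-nitropropan-2-yl methanesulfonate (not isolated) | CC(OS(C)(=O)=O)C[N+](=O)[O-] | intermediate
11 | (E)-1-nitroprop-1-ene | C/C=C/[N+](=O)[O-] | intermediate
12 | vinylmagnesium bromide | C=C[Mg]Br | starting material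
13 | bromomagnesium enolate of trans-3-ethenyl-5-methylcyclohexanone (C1=C2 enolate, not isolated) | C[C@H]1CC(O[Mg]Br)=C[C@H](C=C)C1 | intermediate
14 | bromomagnesium nitronate of 15 (not isolated) | C[C@H]1CC(=O)[C@@H](C(C)C=[N+]([O-])O[Mg]Br)[C@H](C=C)C1 | intermediate
15 | (2R,3S,5R)-3-ethenyl-5-methyl-2-(1-nitropropan-2-yl)cyclohexan-1-one (2,3-trans and 3,5-trans; side-chain methine both epimers) | C[C@H]1CC(=O)[C@@H](C(C)C[N+](=O)[O-])[C@H](C=C)C1 | intermediate
16 | N-tosylhydrazone of 15 (not isolated) | C[C@H]1CC(=NNS(=O)(=O)c2ccc(C)cc2)[C@@H](C(C)C[N+](=O)[O-])[C@H](C=C)C1 | intermediate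
17 | 2-[(1R,2S,4S)-2-ethenyl-4-methylcyclohexyl]-1-nitropropane (C36 epimers) | C[C@H]1CC[C@@H](C(C)C[N+](=O)[O-])[C@H](C=C)C1 | intermediate
18 | 2-[(1R,2S,4S)-2-ethenyl-4-methylcyclohexyl]propanoic acid (C36 epimers, not isolated) | C[C@H]1CC[C@@H](C(C)C(=O)O)[C@H](C=C)C1 | intermediate
19 | methyl 2-[(1R,2S,4S)-2-ethenyl-4-methylcyclohexyl]propanoate (C36 epimers) | C[C@H]1CC[C@@H](C(C)C(=O)OC)[C@H](C=C)C1 | intermediate
20 | lithium enolate of 19 (not isolated) | C[C@H]1CC[C@@H](C(C)=C(OC)O[Li])[C@H](C=C)C1 | intermediate
21 | methyl (2R)-3-(benzyloxy)-2-[(1R,2S,4S)-2-ethenyl-4-methylcyclohexyl]-2-methylpropanoate | C[C@H]1CC[C@@H]([C@@](C)(C(=O)OC)COCc2ccccc2)[C@H](C=C)C1 | intermediate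
22 | (2R)-3-(benzyloxy)-2-[(1R,2S,4S)-2-ethenyl-4-methylcyclohexyl]-2-methylpropanal | C[C@H]1CC[C@@H]([C@@](C)(C=O)COCc2ccccc2)[C@H](C=C)C1 | intermediate
23 | (2R)-2-[(1R,2R,4S)-2-acetyl-4-methylcyclohexyl]-3-(benzyloxy)-2-methylpropanal | C[C@H]1CC[C@@H]([C@@](C)(C=O)COCc2ccccc2)[C@H](C(C)=O)C1 | intermediate
24 | ring B aldol, β-hydroxy ketone with C9 carbinol (not isolated) | C[C@H]1CC[C@@H]2[C@H](C(=O)CC(O)[C@@]2(C)COCc3ccccc3)C1 | intermediate
25 | ring B enone, 4-[(benzyloxy)methyl]-4,7-dimethyl-4a,5,6,7,8,8a-hexahydronaphthalen-1(4H)-one (trans-fused; C37 methyl axial and anti to C5–H; C1 methyl axial) | C[C@H]1CC[C@@H]2[C@H](C(=O)C=C[C@@]2(C)COCc3ccccc3)C1 | intermediate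
26 | equatorial allylic alcohol of 25 (C7–OH cis to methyl C37) | C[C@H]1CC[C@@H]2[C@H]([C@H](O)C=C[C@@]2(C)COCc3ccccc3)C1 | intermediate
27 | axial propanoate (C7–O inverted, cis to C34) | C[C@H]1CC[C@@H]2[C@H]([C@@H](OC(=O)CC)C=C[C@@]2(C)COCc3ccccc3)C1 | intermediate
28 | (E)-trimethylsilyl ketene acetal of 27 (methyl cis to the allylic oxygen, not isolated) | C[C@H]1CC[C@@H]2[C@H]([C@@H](O/C(O[Si](C)(C)C)=C\C)C=C[C@@]2(C)COCc3ccccc3)C1 | intermediate
29 | trimethylsilyl ester of 30 (not isolated) | C[C@H]1CC[C@@H]2[C@H](C=C[C@@H]([C@H](C)C(=O)O[Si](C)(C)C)[C@@]2(C)COCc3ccccc3)C1 | intermediate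
30 | Claisen acid, 2-{1-[(benzyloxy)methyl]-1,6-dimethyl-1,2,4a,5,6,7,8,8a-octahydronaphthalen-2-yl}propanoic acid (C10 arm on C9 cis to C34; C7=C8 alkene) | C[C@H]1CC[C@@H]2[C@H](C=C[C@@H]([C@H](C)C(=O)O)[C@@]2(C)COCc3ccccc3)C1 | intermediate
31 | primary alcohol from 30 (C12–OH) | C[C@H]1CC[C@@H]2[C@H](C=C[C@@H]([C@H](C)CO)[C@@]2(C)COCc3ccccc3)C1 | intermediate
32 | α-branched aldehyde (C12 formyl) | C[C@H]1CC[C@@H]2[C@H](C=C[C@@H]([C@H](C)C=O)[C@@]2(C)COCc3ccccc3)C1 | intermediate
33 | terminal alkene, but-3-en-2-yl arm on C9 with benzyl ether on C34 | C[C@H]1CC[C@@H]2[C@H](C=C[C@@H]([C@H](C)C=C)[C@@]2(C)COCc3ccccc3)C1 | intermediate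
34 | neopentyl alcohol (C34–OH) | C[C@H]1CC[C@@H]2[C@H](C=C[C@@H]([C@H](C)C=C)[C@@]2(C)CO)C1 | intermediate
35 | decalin aldehyde (C34 formyl equatorial on C36, methyl C37 axial, but-3-en-2-yl on C9 cis to the formyl group) | C[C@H]1CC[C@@H]2[C@H](C=C[C@@H]([C@H](C)C=C)[C@@]2(C)C=O)C1 | intermediate
36 | prop-2-yn-1-ol | OCC#C | starting material
37 | (R)-2-methyloxirane, (R)-propylene oxide | C[C@@H]1CO1 | starting material
38 | dilithium salt of prop-2-yn-1-ol (not isolated) | [Li]OCC#C[Li] | intermediate
39 | (5R)-hex-2-yne-1,5-diol | OCC#CC[C@@H](C)O | intermediate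
40 | (2E,5R)-2-(tributylstannyl)hex-2-ene-1,5-diol | CCCC[Sn](CCCC)(CCCC)/C(CO)=C/C[C@@H](C)O | intermediate
41 | pent-1-en-4-yne | C=CCC#C | starting material
42 | dimethyl[(1E)-2-methylpenta-1,4-dien-1-yl]alane (not isolated) | C=CC/C(C)=C/[Al](C)C | intermediate
43 | (1E)-1-iodo-2-methylpenta-1,4-diene | C=CC/C(C)=C/I | intermediate
44 | (2Z,5R)-2-[(1E)-2-methylpenta-1,4-dien-1-yl]hex-2-ene-1,5-diol | C=CC/C(C)=C/C(CO)=C/C[C@@H](C)O | intermediate
45 | bis(tert-butyldimethylsilyl) ether of 44 | C=CC/C(C)=C/C(CO[Si](C)(C)C(C)(C)C)=C/C[C@@H](C)O[Si](C)(C)C(C)(C)C | intermediate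
46 | (R)-lactic acid | C[C@@H](O)C(=O)O | starting material
47 | pivalaldehyde | CC(C)(C)C=O | starting material
48 | (2R,5R)-2-tert-butyl-5-methyl-1,3-dioxolan-4-one (cis) | C[C@H]1O[C@@H](C(C)(C)C)OC1=O | intermediate
49 | (2S)-5-bromo-2-tert-butyl-5-methyl-1,3-dioxolan-4-one (not isolated) | CC1(Br)O[C@@H](C(C)(C)C)OC1=O | intermediate
50 | (R)-2-tert-butyl-5-methylidene-1,3-dioxolan-4-one | C=C1O[C@@H](C(C)(C)C)OC1=O | intermediate
51 | Diels–Alder adduct, ring C spiro-fused to the dioxolanone (C14 and C22 cis to each other and to O28; C16 methyl cis to the lactone carbonyl) | C=CC[C@]1(C)C=C(CO[Si](C)(C)C(C)(C)C)[C@H](C[C@@H](C)O[Si](C)(C)C(C)(C)C)C[C@]12O[C@@H](C(C)(C)C)OC2=O | intermediate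
52 | ring C tertiary α-hydroxy methyl ester (C27–OH and CO2Me) | C=CC[C@]1(C)C=C(CO[Si](C)(C)C(C)(C)C)[C@H](C[C@@H](C)O[Si](C)(C)C(C)(C)C)C[C@@]1(O)C(=O)OC | intermediate
53 | (triphenylphosphoranylidene)acetate ester of 52 (not isolated) | C=CC[C@]1(C)C=C(CO[Si](C)(C)C(C)(C)C)[C@H](C[C@@H](C)O[Si](C)(C)C(C)(C)C)C[C@@]1(OC(=O)C=P(c2ccccc2)(c2ccccc2)c2ccccc2)C(=O)OC | intermediate
54 | spirotetronate methyl ether, 4-methoxy-6-methyl-6-(prop-2-en-1-yl)-8-[(tert-butyldimethylsilyloxy)methyl]-9-[(2R)-2-(tert-butyldimethylsilyloxy)propyl]-1-oxaspiro[4.5]deca-3,7-dien-2-one | C=CC[C@]1(C)C=C(CO[Si](C)(C)C(C)(C)C)[C@H](C[C@@H](C)O[Si](C)(C)C(C)(C)C)C[C@]12OC(=O)C=C2OC | intermediate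
55 | C31-lithio derivative of 54 (not isolated) | C=CC[C@]1(C)C=C(CO[Si](C)(C)C(C)(C)C)[C@H](C[C@@H](C)O[Si](C)(C)C(C)(C)C)C[C@]12OC(=O)C([Li])=C2OC | intermediate
56 | coupled carbinol (C34–OH, both epimers) | C[C@H]1CC[C@@H]2[C@H](C=C[C@@H]([C@H](C)C=C)[C@@]2(C)C(O)C3=C(OC)[C@@]4(C[C@@H](C[C@@H](C)O[Si](C)(C)C(C)(C)C)C(CO[Si](C)(C)C(C)(C)C)=C[C@@]4(C)CC=C)OC3=O)C1 | intermediate
57 | seco ketone (3-acyl-4-methoxy tetronate with two terminal alkenes) | C[C@H]1CC[C@@H]2[C@H](C=C[C@@H]([C@H](C)C=C)[C@@]2(C)C(=O)C3=C(OC)[C@@]4(C[C@@H](C[C@@H](C)O[Si](C)(C)C(C)(C)C)C(CO[Si](C)(C)C(C)(C)C)=C[C@@]4(C)CC=C)OC3=O)C1 | intermediate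
58 | protected macrocycle (O-methyl tetronate, two silyl ethers, (E)-C12=C13) | C[C@H]1CC[C@@H]2[C@H](C=C[C@H]3[C@H](C)/C=C/C[C@]4(C)C=C(CO[Si](C)(C)C(C)(C)C)[C@H](C[C@@H](C)O[Si](C)(C)C(C)(C)C)C[C@]45OC(=O)C(=C5OC)C(=O)[C@@]23C)C1 | intermediate
59 | bis-silyl tetronic acid (target with both hydroxyl groups as silyl ethers) | C[C@H]1CC[C@@H]2[C@H](C=C[C@H]3[C@H](C)/C=C/C[C@]4(C)C=C(CO[Si](C)(C)C(C)(C)C)[C@H](C[C@@H](C)O[Si](C)(C)C(C)(C)C)C[C@]45OC(=O)C(=C5O)C(=O)[C@@]23C)C1 | intermediate
60 | CNP0189906.1 | C[C@H]1CC[C@@H]2[C@H](C=C[C@H]3[C@H](C)/C=C/C[C@]4(C)C=C(CO)[C@H](C[C@@H](C)O)C[C@]45OC(=O)C(=C5O)C(=O)[C@@]23C)C1 | target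

**Totals**

Total step count: 35. Longest linear sequence: 23 steps (steps 1–3, 6–20 and 31–35, from (R)-pulegone). The ring C/D branch (steps 21, 22, 24, 25, 28–30) is fed by steps 23, 26 and 27, and the nitroalkene by steps 4 and 5.

**Steps most likely to fail**

1. Step 28 (Diels–Alder reaction). The C15–C27 bond joins two fully substituted carbons, so the cycloaddition may be too slow at temperatures the diene tolerates; the diene carries methyl C16 on the inside of its s-cis form and may undergo a 1,5-hydrogen shift, the dienophile may polymerise, or exo and facial control may erode. The fallback sets out from 45 and returns at 52. A Lewis-acid-catalysed Diels–Alder reaction at −78 °C with 2-bromoacrolein under a chiral oxazaborolidine (the antipode that exposes the Si face of the brominated carbon) should give α-bromo aldehyde F1 with the formyl group exo. Pinnick oxidation (NaClO2, NaH2PO4, 2-methylbut-2-ene) gives α-bromo acid F2. Aqueous K2CO3 then replaces bromide by hydroxyl with net retention through the α-lactone to give α-hydroxy acid F3, and TMSCHN2 gives 52.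

2. Step 33 (ring-closing metathesis). Oligomerisation by cross-metathesis, or closure to the (Z)-alkene, may compete because the 11-membered ring spans two quaternary centres and is strained. The fallback sets out from 35 and 52 and returns at 59, bypassing steps 30–34. Cross-metathesis of the vinyl group of 35 with the allyl group of 52 (second-generation Grubbs catalyst, where an acyclic disubstituted alkene normally forms with (E)-geometry) gives hydroxy ester aldehyde F4. Roskamp homologation of the aldehyde with tert-butyl diazoacetate and SnCl2 gives β-keto ester F5. Thermolysis in dilute refluxing toluene generates the acylketene, which the tertiary alcohol traps to close the 12-membered keto lactone F6. Lacey–Dieckmann cyclisation with KOtBu then forms ring D, contracts the macrocycle and gives 59.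

3. Step 15 (Ireland–Claisen rearrangement). Leakage through the chair-like transition state, or incomplete (E)-selectivity in the enolisation, would erode the C10 configuration; C9 is safe because the shift is suprafacial. The fallback sets out from 26 and returns at 31. Mitsunobu inversion with acetic acid gives axial acetate F7. Ireland–Claisen rearrangement gives acetic acid derivative F8, with C9 set and no C10 centre. Acylation of lithiated (S)-4-benzyl-1,3-oxazolidin-2-one through the pivaloyl mixed anhydride gives imide F9. Methylation of its sodium (Z)-enolate (NaN(SiMe3)2, MeI), anti to the benzyl group, gives methylated imide F10, and LiBH4 removes the auxiliary to give 31.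

**Further compounds**

F1 | step 28 | 1-bromo-2-methyl-2-(prop-2-en-1-yl)-4-[(tert-butyldimethylsilyloxy)methyl]-5-[(2R)-2-(tert-butyldimethylsilyloxy)propyl]cyclohex-3-ene-1-carbaldehyde (ring configuration as in 52, Br in place of OH) | C=CC[C@]1(C)C=C(CO[Si](C)(C)C(C)(C)C)[C@H](C[C@@H](C)O[Si](C)(C)C(C)(C)C)C[C@@]1(Br)C=O
F2 | step 28 | corresponding 1-bromocyclohex-3-ene-1-carboxylic acid | C=CC[C@]1(C)C=C(CO[Si](C)(C)C(C)(C)C)[C@H](C[C@@H](C)O[Si](C)(C)C(C)(C)C)C[C@@]1(Br)C(=O)O
F3 | step 28 | corresponding 1-hydroxycyclohex-3-ene-1-carboxylic acid (free acid of 52) | C=CC[C@]1(C)C=C(CO[Si](C)(C)C(C)(C)C)[C@H](C[C@@H](C)O[Si](C)(C)C(C)(C)C)C[C@@]1(O)C(=O)O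
F4 | step 33 | cross-metathesis product of 35 and 52 with (E)-C12=C13, C34 aldehyde and C27 hydroxy ester | C[C@H]1CC[C@@H]2[C@H](C=C[C@@H]([C@H](C)/C=C/C[C@]3(C)C=C(CO[Si](C)(C)C(C)(C)C)[C@H](C[C@@H](C)O[Si](C)(C)C(C)(C)C)C[C@@]3(O)C(=O)OC)[C@@]2(C)C=O)C1
F5 | step 33 | tert-butyl β-keto ester from F4 (C36–C(=O)CH2CO2tBu) | C[C@H]1CC[C@@H]2[C@H](C=C[C@@H]([C@H](C)/C=C/C[C@]3(C)C=C(CO[Si](C)(C)C(C)(C)C)[C@H](C[C@@H](C)O[Si](C)(C)C(C)(C)C)C[C@@]3(O)C(=O)OC)[C@@]2(C)C(=O)CC(=O)OC(C)(C)C)C1
F6 | step 33 | 12-membered keto lactone (O28–C29 ester, C27 methyl ester intact) | C[C@H]1CC[C@@H]2[C@H](C=C[C@H]3[C@H](C)/C=C/C[C@]4(C)C=C(CO[Si](C)(C)C(C)(C)C)[C@H](C[C@@H](C)O[Si](C)(C)C(C)(C)C)C[C@]4(C(=O)OC)OC(=O)CC(=O)[C@@]23C)C1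
F7 | step 15 | axial C7 acetate (acetate analogue of 27) | C[C@H]1CC[C@@H]2[C@H]([C@@H](OC(C)=O)C=C[C@@]2(C)COCc3ccccc3)C1
F8 | step 15 | C9 acetic acid (30 without the C10 methyl group) | C[C@H]1CC[C@@H]2[C@H](C=C[C@@H](CC(=O)O)[C@@]2(C)COCc3ccccc3)C1
F9 | step 15 | N-acyl (S)-4-benzyl-1,3-oxazolidin-2-one of F8 | C[C@H]1CC[C@@H]2[C@H](C=C[C@@H](CC(=O)N3[C@@H](Cc4ccccc4)COC3=O)[C@@]2(C)COCc5ccccc5)C1
F10 | step 15 | α-methylated imide (C10 configured as in 30) | C[C@H]1CC[C@@H]2[C@H](C=C[C@@H]([C@H](C)C(=O)N3[C@@H](Cc4ccccc4)COC3=O)[C@@]2(C)COCc5ccccc5)C1
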